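**Plan**

1. Labdane numbering is used throughout (C19 = carboxyl carbon on C4, C17 = exocyclic methylene carbon, C20 = methyl on C10); the target is (4S,5R,7R,9R,10R,12E).
2. Retrosynthesis: the acetate and the C19 methyl ester go first. C14=C15 and C12=C13 (two Wittig olefinations) and C11–C12 (one-carbon homologation) lead back to a C11 ester. The 7α-OH/C8=C17 pair is traced through a [2,3] sulfoxide–sulfenate shift and a 1,4-hydrothiolation to a 6,8(17)-diene.
3. Enabling feature: ring B (C5–C10) carries the exocyclic C8=C17 alkene next to the cis C9–C11/C10–C20 pair. It is therefore the cycloadduct of a vinylallene (C5=C6–C7=C8=C17) and an (E)-enoate (C9=C10–C11) tied through C1–C4; cutting C8–C9 and C5–C10 together opens rings B and A to an acyclic triene.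
4. Forward: malonate allylation (C3–C4), desymmetrising reduction, B-alkyl Suzuki coupling (C1–C10), Takai olefination (C5=C6) and Stille allenylation (C6–C7) build the chain. One intramolecular Diels–Alder reaction closes rings A and B; ring B oxygenation, side-chain growth, ester cleavage and acetylation follow.
5. Stereochemistry: C4 from catalytic desymmetrisation of a malonate; C5, C9 and C10 in the cycloaddition (E-enoate geometry, ester-endo/tether-exo transition state, C4 as relay); C7 by axial oxygen delivery in the [2,3] shift; 12E from a stabilised ylide.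

Key step: step 8

**Route**

Step 1
Reactants: 1 dimethyl 2-methylmalonate
Product: 2 dimethyl 2-allyl-2-methylmalonate
Conditions: NaH, THF, 0 °C; allyl bromide, 0 °C → rt
Reagents that add atoms: allyl bromide, C=CCBr
Why: Malonic ester alkylation of the sodium enolate with an allylic bromide is fast and can occur only once at the single remaining C–H; no stereocentre is formed.

Step 2
Reactants: 2 dimethyl 2-allyl-2-methylmalonate
Product: 4 methyl (2S)-2-(hydroxymethyl)-2-methylpent-4-enoate, via silyl ether 3 (not isolated)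
Conditions: ZnEt2 (10 mol%), chiral tetradentate ProPhenol-type ligand (5 mol%), HSiMe(OEt)2, THF, rt; then K2CO3, MeOH
Reagents that add atoms: none
Why: Catalytic desymmetrising hydrosilylation (mono-reduction) of a prochiral 2,2-disubstituted malonate: the dinuclear zinc–aminoalcohol catalyst binds both ester carbonyls and should reduce only the pro-R ester, so the ligand enantiomer sets C4 as S, and the hydroxy ester formed is not reduced further.

Step 3
Reactants: 5 methyl acetoacetate
Product: 6 methyl (2E)-3-{[(trifluoromethyl)sulfonyl]oxy}but-2-enoate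
Conditions: Tf2O, aq. Me4NOH, hexane, 5 °C
Reagents that add atoms: triflic anhydride, O=S(=O)(OS(=O)(=O)C(F)(F)F)C(F)(F)F
Why: O-Triflation of the β-keto ester enolate with a non-chelating tetraalkylammonium counter-ion should give the (E)-enol triflate (triflate trans to the ester), which fixes the later C9=C10 dienophile geometry.

Step 4
Reactants: 4 methyl (2S)-2-(hydroxymethyl)-2-methylpent-4-enoate; 6 methyl (2E)-3-{[(trifluoromethyl)sulfonyl]oxy}but-2-enoate
Product: 8 dimethyl (2E,7S)-7-(hydroxymethyl)-3,7-dimethyloct-2-enedioate, via bis-boryl adduct 7 (not isolated)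
Conditions: 9-BBN (2.2 equiv), THF, 0 °C → rt; then 6, Pd(dppf)Cl2 (5 mol%), 3 M aq. K3PO4, DMF, rt
Reagents that add atoms: none
Why: Anti-Markovnikov hydroboration of the terminal alkene followed by B-alkyl Suzuki–Miyaura coupling proceeds with retention at the sp2 carbon, so the (E)-trisubstituted enoate (C20 methyl cis to C11) should result, with the esters and the alcohol (as its borinate) tolerated.

Step 5
Reactants: 8 dimethyl (2E,7S)-7-(hydroxymethyl)-3,7-dimethyloct-2-enedioate
Product: 9 dimethyl (2E,7S)-7-formyl-3,7-dimethyloct-2-enedioate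
Conditions: Dess–Martin periodinane, CH2Cl2, rt
Reagents that add atoms: none
Why: Dess–Martin oxidation of the neopentylic primary alcohol gives the aldehyde, which cannot epimerise because C4 is quaternary.

Step 6
Reactants: 9 dimethyl (2E,7S)-7-formyl-3,7-dimethyloct-2-enedioate
Product: 10 dimethyl (2E,7S)-7-[(E)-2-iodoethenyl]-3,7-dimethyloct-2-enedioate
Conditions: CrCl2 (6 equiv), CHI3 (2 equiv), THF, 0 °C → rt
Reagents that add atoms: iodoform, IC(I)I
Why: Takai iodo-olefination converts hindered, non-enolisable aldehydes into (E)-vinyl iodides and leaves both esters and the enoate untouched, which sets the (E)-C5=C6 alkene of the diene.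

Step 7
Reactants: 10 dimethyl (2E,7S)-7-[(E)-2-iodoethenyl]-3,7-dimethyloct-2-enedioate
Product: 11 dimethyl (2E,7S)-3,7-dimethyl-7-[(1E)-penta-1,3,4-trien-1-yl]oct-2-enedioate
Conditions: allenyl-SnBu3 (1.5 equiv), Pd2(dba)3 (2.5 mol%), AsPh3 (10 mol%), LiCl, DMF, rt
Reagents that add atoms: tributyl(propa-1,2-dien-1-yl)stannane, C=C=C[Sn](CCCC)(CCCC)CCCC
Why: Stille coupling of the vinyl iodide with the allenylstannane should transfer the allenyl group with retention of the (E)-alkene geometry and give the terminal vinylallene at room temperature, mild enough to avoid premature cycloaddition.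

Step 8
Reactants: 11 dimethyl (2E,7S)-3,7-dimethyl-7-[(1E)-penta-1,3,4-trien-1-yl]oct-2-enedioate
Product: 12 dimethyl 12,13,14,15,16-pentanorlabda-6,8(17)-diene-11,19-dioate (trans-fused; 5α-H, 9α-H, 10β-CH3, 4β-CO2CH3)
Conditions: PhMe (0.01 M), BHT (cat.), sealed tube, 130 °C
Reagents that add atoms: none
Why: Thermal intramolecular Diels–Alder reaction: the s-cis vinylallene (C5=C6–C7=C8) adds suprafacially, in a concerted but asynchronous [4+2] process, to the tethered (E)-enoate C9=C10, forming C8–C9 and C5–C10 in one operation while the distal allene π bond remains as the exocyclic C8=C17 methylene. The closest known reaction type is the intramolecular cycloaddition of vinylallenes in 1,7,9-decatriene-type substrates. Ring B is closed as the new cyclohexene in the fused mode (both new bonds) and ring A as the tether ring through C5–C10, the four-atom tether C1–C4 excluding the bridged regiochemistry. C9 and C10 are set together by the (E)-geometry of the dienophile (C20 methyl and C11 ester stay cis), and C5 relative to C10 by the chair-like, tether-exo transition state with the ester endo, which gives the trans ring fusion (5α-H, 10β-CH3). The absolute sense is relayed from C4: the ester (smaller A value than methyl) should take the pseudo-axial position syn to the developing axial C10 methyl, giving 4β-CO2CH3/10β-CH3 as in the target. The step needs endo-over-exo and C4-controlled facial selectivity, supported by the C4 quaternary centre and the C10 methyl (both destabilise the tether-endo, cis-fused arrangement) though only moderately biased thermally, while release of allene strain and the unhindered sp-hybridised C8 terminus should let the congested C5–C10 bond form at moderate temperature.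

Step 9
Reactants: 12 dimethyl 12,13,14,15,16-pentanorlabda-6,8(17)-diene-11,19-dioate
Product: 13 dimethyl 17-(phenylsulfanyl)-12,13,14,15,16-pentanorlabd-7-ene-11,19-dioate
Conditions: PhSH (1.2 equiv), BEt3 (0.2 equiv), air, PhMe, 0 °C
Reagents that add atoms: thiophenol, Sc1ccccc1
Why: Radical-chain hydrothiolation of a conjugated diene (thiol–diene addition): the thiyl radical adds to the unhindered terminal C17 and the allyl radical should take up hydrogen at secondary C6 rather than tertiary C8, giving the 1,4-adduct with the more substituted C7=C8 alkene and no new stereocentre.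

Step 10
Reactants: 13 dimethyl 17-(phenylsulfanyl)-12,13,14,15,16-pentanorlabd-7-ene-11,19-dioate
Product: 16 dimethyl 7α-hydroxy-12,13,14,15,16-pentanorlabd-8(17)-ene-11,19-dioate, via allylic sulfoxide 14 (not isolated), via allylic sulfenate 15 (not isolated)
Conditions: mCPBA (1.0 equiv), CH2Cl2, −78 °C; then P(OMe)3 (3 equiv), MeOH, rt → 40 °C
Reagents that add atoms: mCPBA, OOC(=O)c1cccc(Cl)c1
Why: Mislow–Evans rearrangement: chemoselective S-oxidation gives the allylic sulfoxide, whose reversible suprafacial [2,3]-sigmatropic shift to the sulfenate is drained by the neutral thiophile, and the shift onto the ring carbon should form the C7–O bond axially (α face, chair-like transition state), setting 7α-OH together with the exocyclic C8=C17 alkene.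

Step 11
Reactants: 16 dimethyl 7α-hydroxy-12,13,14,15,16-pentanorlabd-8(17)-ene-11,19-dioate
Product: 17 methyl 7α-hydroxy-11-oxo-12,13,14,15,16-pentanorlabd-8(17)-en-19-oate
Conditions: i-Bu2AlH (2.2 equiv), CH2Cl2, −78 °C; aq. KNaC4H4O6
Reagents that add atoms: none
Why: Partial reduction of a methyl ester to the aldehyde through the tetrahedral aluminium hemiacetal that is stable at −78 °C; the equatorial C11 ester on secondary C9 should react in preference to the axial, neopentylic C19 ester, and the C7 hydroxyl only consumes one equivalent of hydride.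

Step 12
Reactants: 17 methyl 7α-hydroxy-11-oxo-12,13,14,15,16-pentanorlabd-8(17)-en-19-oate
Product: 18 methyl 7α-hydroxy-12-methoxy-13,14,15,16-tetranorlabda-8(17),11-dien-19-oate (E/Z mixture at C11=C12)
Conditions: MeOCH2PPh3Cl, KN(SiMe3)2, THF, 0 °C; then 17, −78 → 0 °C
Reagents that add atoms: (methoxymethyl)triphenylphosphonium chloride, COC[P+](c1ccccc1)(c1ccccc1)c1ccccc1.[Cl-]
Why: Wittig methoxymethylenation (one-carbon homologation): the non-stabilised ylide should add to the hindered aldehyde at low temperature faster than it enolises it, so the C9 configuration is kept.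

Step 13
Reactants: 18 methyl 7α-hydroxy-12-methoxy-13,14,15,16-tetranorlabda-8(17),11-dien-19-oate
Product: 19 methyl 7α-hydroxy-12-oxo-13,14,15,16-tetranorlabd-8(17)-en-19-oate
Conditions: 1 M aq. HCl, THF, 0 °C → rt
Reagents that add atoms: water, O
Why: Acid-catalysed enol ether hydrolysis liberates the homologated C12 aldehyde, and the secondary allylic alcohol and exocyclic alkene should survive dilute acid at or below room temperature.

Step 14
Reactants: 19 methyl 7α-hydroxy-12-oxo-13,14,15,16-tetranorlabd-8(17)-en-19-oate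
Product: 20 methyl (12E)-7α-hydroxy-14-oxo-15-norlabda-8(17),12-dien-19-oate
Conditions: Ph3P=C(CH3)CHO (1.5 equiv), PhMe, 90 °C
Reagents that add atoms: 2-(triphenylphosphoranylidene)propanal, CC(C=O)=P(c1ccccc1)(c1ccccc1)c1ccccc1
Why: Wittig olefination with a stabilised ylide is aldehyde-selective and (E)-selective, setting the trisubstituted C12=C13 alkene with C11 trans to the formyl group.

Step 15
Reactants: 20 methyl (12E)-7α-hydroxy-14-oxo-15-norlabda-8(17),12-dien-19-oate
Product: 21 methyl (12E)-7α-hydroxylabda-8(17),12,14-trien-19-oate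
Conditions: MePPh3Br, KN(SiMe3)2, THF, 0 °C; then 20, −78 → 0 °C
Reagents that add atoms: methyltriphenylphosphonium bromide, C[P+](c1ccccc1)(c1ccccc1)c1ccccc1.[Br-]
Why: Wittig methylenation of the enal completes the (12E)-1,3-diene by 1,2-addition without touching the existing alkene geometry, the free hydroxyl only consuming ylide.

Step 16
Reactants: 21 methyl (12E)-7α-hydroxylabda-8(17),12,14-trien-19-oate
Product: 22 (12E)-7α-hydroxylabda-8(17),12,14-trien-19-oic acid
Conditions: n-PrSLi (from n-PrSH and n-BuLi), HMPA, rt; then 1 M aq. HCl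
Reagents that add atoms: none
Why: Nucleophilic ester cleavage by SN2 attack of the soft thiolate on the methyl carbon avoids the tetrahedral pathway that the axial, neopentylic C19 carbonyl resists and should leave the diene and the allylic alcohol intact.

Step 17
Reactants: 22 (12E)-7α-hydroxylabda-8(17),12,14-trien-19-oic acid
Product: 24 (12E)-7α-acetoxylabda-8(17),12,14-trien-19-oic acid, via mixed anhydride 23 (not isolated)
Conditions: Ac2O, pyridine, DMAP (cat.), CH2Cl2, rt; then H2O, THF, rt
Reagents that add atoms: acetic anhydride, CC(=O)OC(C)=O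
Why: Nucleophile-catalysed acetylation of the axial secondary alcohol, with any mixed anhydride formed at the C19 carboxyl hydrolysed selectively in the aqueous stage because the C7 acetate ester is far less electrophilic; no stereocentre is affected.

**Compound list**

1 | dimethyl 2-methylmalonate | COC(=O)C(C)C(=O)OC | starting material
2 | dimethyl 2-allyl-2-methylmalonate | C=CCC(C)(C(=O)OC)C(=O)OC | intermediate
3 | methyl (2S)-2-({[diethoxy(methyl)silyl]oxy}methyl)-2-methylpent-4-enoate | C=CC[C@](C)(C(=O)OC)CO[Si](C)(OCC)OCC | intermediate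
4 | methyl (2S)-2-(hydroxymethyl)-2-methylpent-4-enoate | C=CC[C@](C)(C(=O)OC)CO | intermediate
5 | methyl acetoacetate | CC(=O)CC(=O)OC | starting material
6 | methyl (2E)-3-{[(trifluoromethyl)sulfonyl]oxy}but-2-enoate | COC(=O)/C=C(\C)OS(=O)(=O)C(F)(F)F | intermediate
7 | methyl (2S)-5-(9-borabicyclo[3.3.1]nonan-9-yl)-2-{[(9-borabicyclo[3.3.1]nonan-9-yl)oxy]methyl}-2-methylpentanoate | C1CCC2CCCC1B2CCC[C@](C)(C(=O)OC)COB1C2CCCC1CCC2 | intermediate
8 | dimethyl (2E,7S)-7-(hydroxymethyl)-3,7-dimethyloct-2-enedioate | COC(=O)/C=C(\C)CCC[C@](C)(C(=O)OC)CO | intermediate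
9 | dimethyl (2E,7S)-7-formyl-3,7-dimethyloct-2-enedioate | COC(=O)/C=C(\C)CCC[C@](C)(C(=O)OC)C=O | intermediate
10 | dimethyl (2E,7S)-7-[(E)-2-iodoethenyl]-3,7-dimethyloct-2-enedioate | COC(=O)/C=C(\C)CCC[C@](C)(C(=O)OC)/C=C/I | intermediate
11 | dimethyl (2E,7S)-3,7-dimethyl-7-[(1E)-penta-1,3,4-trien-1-yl]oct-2-enedioate | COC(=O)/C=C(\C)CCC[C@](C)(C(=O)OC)/C=C/C=C=C | intermediate
12 | dimethyl 12,13,14,15,16-pentanorlabda-6,8(17)-diene-11,19-dioate (5α-H, 9α-H, 10β-CH3, 4β-CO2CH3) | COC(=O)[C@H]1C(=C)C=C[C@@H]2[C@]1(C)CCC[C@]2(C)C(=O)OC | intermediate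
13 | dimethyl 17-(phenylsulfanyl)-12,13,14,15,16-pentanorlabd-7-ene-11,19-dioate | COC(=O)[C@H]1C(CSc3ccccc3)=CC[C@@H]2[C@]1(C)CCC[C@]2(C)C(=O)OC | intermediate
14 | dimethyl 17-(phenylsulfinyl)-12,13,14,15,16-pentanorlabd-7-ene-11,19-dioate (both sulfur epimers) | COC(=O)[C@H]1C(CS(=O)c3ccccc3)=CC[C@@H]2[C@]1(C)CCC[C@]2(C)C(=O)OC | intermediate
15 | dimethyl 7α-[(phenylsulfanyl)oxy]-12,13,14,15,16-pentanorlabd-8(17)-ene-11,19-dioate | COC(=O)[C@H]1C(=C)[C@H](OSc3ccccc3)C[C@@H]2[C@]1(C)CCC[C@]2(C)C(=O)OC | intermediate
16 | dimethyl 7α-hydroxy-12,13,14,15,16-pentanorlabd-8(17)-ene-11,19-dioate | COC(=O)[C@H]1C(=C)[C@H](O)C[C@@H]2[C@]1(C)CCC[C@]2(C)C(=O)OC | intermediate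
17 | methyl 7α-hydroxy-11-oxo-12,13,14,15,16-pentanorlabd-8(17)-en-19-oate | O=C[C@H]1C(=C)[C@H](O)C[C@@H]2[C@]1(C)CCC[C@]2(C)C(=O)OC | intermediate
18 | methyl 7α-hydroxy-12-methoxy-13,14,15,16-tetranorlabda-8(17),11-dien-19-oate (E/Z mixture at C11=C12) | COC=C[C@H]1C(=C)[C@H](O)C[C@@H]2[C@]1(C)CCC[C@]2(C)C(=O)OC | intermediate
19 | methyl 7α-hydroxy-12-oxo-13,14,15,16-tetranorlabd-8(17)-en-19-oate | O=CC[C@H]1C(=C)[C@H](O)C[C@@H]2[C@]1(C)CCC[C@]2(C)C(=O)OC | intermediate
20 | methyl (12E)-7α-hydroxy-14-oxo-15-norlabda-8(17),12-dien-19-oate | O=C/C(C)=C/C[C@H]1C(=C)[C@H](O)C[C@@H]2[C@]1(C)CCC[C@]2(C)C(=O)OC | intermediate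
21 | methyl (12E)-7α-hydroxylabda-8(17),12,14-trien-19-oate | C=C/C(C)=C/C[C@H]1C(=C)[C@H](O)C[C@@H]2[C@]1(C)CCC[C@]2(C)C(=O)OC | intermediate
22 | (12E)-7α-hydroxylabda-8(17),12,14-trien-19-oic acid | C=C/C(C)=C/C[C@H]1C(=C)[C@H](O)C[C@@H]2[C@]1(C)CCC[C@]2(C)C(=O)O | intermediate
23 | acetic (12E)-7α-acetoxylabda-8(17),12,14-trien-19-oic anhydride | C=C/C(C)=C/C[C@H]1C(=C)[C@H](OC(C)=O)C[C@@H]2[C@]1(C)CCC[C@]2(C)C(=O)OC(C)=O | intermediate
24 | (12E)-7α-acetoxylabda-8(17),12,14-trien-19-oic acid (4S,5R,7R,9R,10R) | C=C/C(C)=C/C[C@H]1C(=C)[C@H](OC(C)=O)C[C@@H]2[C@]1(C)CCC[C@]2(C)C(=O)O | target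

**Step count and risks**

Total step count: 17. Longest linear sequence: 16 steps (steps 1, 2 and 4 to 17, from 1); step 3 is a one-step branch.

The three steps most likely to fail:

Step 8. The C4 centre may differentiate the two diene faces only weakly at 130 °C, the ester-exo (cis-fused) transition state may leak through, or the allene may oligomerise before it cyclises. The fallback changes the dienophile and the mode of activation and sets out from 11. The conjugated ester is reduced selectively (i-Bu2AlH, CH2Cl2, −78 °C) to the C11 allylic alcohol F1, which is oxidised (MnO2, CH2Cl2) to the enal F2. The enal is cyclised as its Me2AlCl complex at −78 to −20 °C, a Lewis-acid-promoted intramolecular Diels–Alder reaction in which the same energy differences should give higher endo and facial selectivity, to the tricyclic-free decalin aldehyde F3. Pinnick oxidation (NaClO2, NaH2PO4, 2-methylbut-2-ene) gives the C11 acid F4, and methylation with TMSCHN2 comes back to the route at 12.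

Step 9. Hydrogen-atom transfer may go to the wrong terminus of the allyl radical, or thiyl radicals may reversibly abstract the doubly activated C9–H, which would epimerise C9 or move the alkene into conjugation with the C11 ester. The fallback carries the C7 oxygen through the cycloaddition, so no diene functionalisation is needed, and sets out from 9. Horner–Wadsworth–Emmons olefination with dimethyl [2-oxo-4-(phenylsulfanyl)butyl]phosphonate (LiCl, i-Pr2NEt, MeCN) gives the (E)-enone F5, and TBSOTf/Et3N converts it into the 2-silyloxydiene F6. Thermal intramolecular Diels–Alder reaction (PhMe, 150 °C) should give the decalin silyl enol ether F7, which dilute HCl in THF hydrolyses to the C7 ketone F8. LiBH(s-Bu)3 at −78 °C attacks from the equatorial side to give the axial 7α-alcohol F9. Oxidation with NaIO4 gives the sulfoxide F10, and its thermal syn-elimination (PhMe, CaCO3, 110 °C) can only involve C8–H and comes back to the route at 16.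

Step 2. The catalyst may not discriminate well enough between the methyl and allyl groups, giving low enantioselectivity, or reduction of the second ester may compete. The fallback replaces the reductive desymmetrisation by an enzymatic one and sets out from 2. Pig liver esterase (pH 7.5 phosphate buffer, rt) should hydrolyse one enantiotopic ester to the (S)-half-ester F11. The acid is activated as its mixed ethyl carbonic anhydride F12 (ClCO2Et, Et3N, THF, −10 °C) and reduced with NaBH4, which leaves the methyl ester and the alkene untouched and comes back to the route at 4.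

**Further compounds**

F1 | step 8 | methyl (2S,6E)-8-hydroxy-2,6-dimethyl-2-[(1E)-penta-1,3,4-trien-1-yl]oct-6-enoate | OC/C=C(\C)CCC[C@](C)(C(=O)OC)/C=C/C=C=C
F2 | step 8 | methyl (2S,6E)-2,6-dimethyl-8-oxo-2-[(1E)-penta-1,3,4-trien-1-yl]oct-6-enoate | O=C/C=C(\C)CCC[C@](C)(C(=O)OC)/C=C/C=C=C
F3 | step 8 | methyl 11-oxo-12,13,14,15,16-pentanorlabda-6,8(17)-dien-19-oate | O=C[C@H]1C(=C)C=C[C@@H]2[C@]1(C)CCC[C@]2(C)C(=O)OC
F4 | step 8 | 19-methoxy-19-oxo-12,13,14,15,16-pentanorlabda-6,8(17)-dien-11-oic acid | OC(=O)[C@H]1C(=C)C=C[C@@H]2[C@]1(C)CCC[C@]2(C)C(=O)OC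
F5 | step 9 | dimethyl (2E,7S)-3,7-dimethyl-7-[(1E)-3-oxo-5-(phenylsulfanyl)pent-1-en-1-yl]oct-2-enedioate | COC(=O)/C=C(\C)CCC[C@](C)(C(=O)OC)/C=C/C(=O)CCSc1ccccc1
F6 | step 9 | dimethyl (2E,7S)-7-[(1E,3Z)-3-{[tert-butyl(dimethyl)silyl]oxy}-5-(phenylsulfanyl)penta-1,3-dien-1-yl]-3,7-dimethyloct-2-enedioate | COC(=O)/C=C(\C)CCC[C@](C)(C(=O)OC)/C=C/C(O[Si](C)(C)C(C)(C)C)=C/CSc1ccccc1
F7 | step 9 | dimethyl 7-{[tert-butyl(dimethyl)silyl]oxy}-17-(phenylsulfanyl)-12,13,14,15,16-pentanorlabd-6-ene-11,19-dioate (C8 epimers) | COC(=O)[C@H]1C(CSc3ccccc3)C(O[Si](C)(C)C(C)(C)C)=C[C@@H]2[C@]1(C)CCC[C@]2(C)C(=O)OC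
F8 | step 9 | dimethyl 7-oxo-17-(phenylsulfanyl)-12,13,14,15,16-pentanorlabdane-11,19-dioate (C8 epimers) | COC(=O)[C@H]1C(CSc3ccccc3)C(=O)C[C@@H]2[C@]1(C)CCC[C@]2(C)C(=O)OC
F9 | step 9 | dimethyl 7α-hydroxy-17-(phenylsulfanyl)-12,13,14,15,16-pentanorlabdane-11,19-dioate (C8 epimers) | COC(=O)[C@H]1C(CSc3ccccc3)[C@H](O)C[C@@H]2[C@]1(C)CCC[C@]2(C)C(=O)OC
F10 | step 9 | dimethyl 7α-hydroxy-17-(phenylsulfinyl)-12,13,14,15,16-pentanorlabdane-11,19-dioate (C8 and sulfur epimers) | COC(=O)[C@H]1C(CS(=O)c3ccccc3)[C@H](O)C[C@@H]2[C@]1(C)CCC[C@]2(C)C(=O)OC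
F11 | step 2 | (2S)-2-(methoxycarbonyl)-2-methylpent-4-enoic acid | C=CC[C@](C)(C(=O)OC)C(=O)O
F12 | step 2 | mixed ethyl carbonic anhydride of F11 | C=CC[C@](C)(C(=O)OC)C(=O)OC(=O)OCC
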